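**Retrosynthetic overview**

1. The target is upper unit–(C4→C6)–middle unit–(C4→C6)–lower unit, each a 7,8,4'-trioxygenated (2R,3R)-2,3-cis flavan. Cutting the two interflavan C4–C6 bonds (Friedel–Crafts) leaves three copies of one monomer, 9.
2. Ring C of 9 is cut at C3–C4 and O1–C2: a [4+2] union of the 2-hydroxyaryl oxocarbenium ion from aldehyde 3 (C4, C4a, C8a, O1) with (Z)-enol acetate 6 (C2, C3, O3, ring B).
3. Enabling feature: in every unit O1 sits on C8a, ortho to the benzylic C4 on C4a of ring A. This is a latent 1-oxadiene O1=C8a–C4a=C4 whose C4 cation is para to O7; C2 is benzylic to the 4'-oxygenated ring B, and the cis C2-aryl/C3–O pair maps onto a (Z)-alkene.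
4. The 3-O-acetyl group delivered by 6 then steers C4 in all three units: aryl capture trans (4β bonds of upper and middle unit), water capture cis (4α-OH of lower unit).
5. Ring order: ring C of the monomer is formed once (step 3) and used three times; the chain grows lower → middle → upper unit (steps 6, 7), and no further ring is formed.

Key step: step 3

Remark: flavan numbering and ring letters apply to every unit (ring A = benzo ring C4a–C8a, ring B = 4-oxyphenyl on C2, ring C = pyran); epioritin = (2R,3R)-2,3-cis-7,8,4'-trihydroxyflavan-3-ol, teracacidin = its 4α-ol, α being the face of the C2 aryl group; 9 is drawn as the endo adduct (4-OMe cis), an assumption without consequence because every later step ionises C4, and the enantiomer of the acid that gives the (2R,3R) series is used, the sense of induction to be confirmed on the first run.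

**Step 1**
Reactants: 1 2,3,4-trihydroxybenzaldehyde; 2 benzyl bromide
Product: 3 3,4-bis(benzyloxy)-2-hydroxybenzaldehyde
Conditions: BnBr (2.05 equiv), K2CO3 (2.1 equiv), DMF, rt
Reagents that add atoms: benzyl bromide (BrCc1ccccc1)
Why: Williamson etherification in which the 2-OH, held in a hydrogen bond to the formyl group, is the least nucleophilic phenoxide, so that O4 and then O3 should be benzylated.

**Step 2**
Reactants: 4 1-(benzyloxy)-4-ethynylbenzene; 5 acetic acid
Product: 6 (Z)-2-[4-(benzyloxy)phenyl]ethenyl acetate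
Conditions: [RuCl2(p-cymene)]2 (1 mol%), P(4-ClC6H4)3 (3 mol%), DMAP (4 mol%), toluene, 60 °C
Reagents that add atoms: acetic acid (CC(=O)O)
Why: Ru-catalysed anti-Markovnikov hydro-acyloxylation of a terminal alkyne through a ruthenium vinylidene, in which trans addition of the carboxylate should give the (Z)-enol ester that later encodes the cis C2/C3 relationship.

**Step 3**
Reactants: 3 3,4-bis(benzyloxy)-2-hydroxybenzaldehyde; 6 (Z)-2-[4-(benzyloxy)phenyl]ethenyl acetate; 7 trimethyl orthoformate
Product: 9 (2R,3R,4R)-7,8-bis(benzyloxy)-2-[4-(benzyloxy)phenyl]-4-methoxychroman-3-yl acetate, via dimethyl acetal 8 (not isolated)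
Conditions: 3,3'-bis(2,4,6-triisopropylphenyl)-1,1'-binaphthyl-2,2'-diyl N-triflylphosphoramide (5 mol%, the appropriate enantiomer for the 2R,3R adduct), HC(OMe)3 (1.2 equiv), toluene, rt; then 5 Å MS, 6 (1.5 equiv), −40 °C
Reagents that add atoms: trimethyl orthoformate (COC(OC)OC)
Why: Proposed new method: the acid ionises acetal 8 to the 2-hydroxyaryl O-methyl oxocarbenium ion (a protonated ortho-quinone methide, the 1-oxadiene O1=C8a–C4a=C4), ion-paired with the chiral phosphoramide anion that is hydrogen-bonded to O1–H; C3 of enol acetate 6, made the nucleophilic terminus by the 4-benzyloxyphenyl group (the acetoxy group is a much weaker donor), bonds to C4 while O1 closes on the incipient 4-alkoxybenzylic C2 in a concerted, asynchronous inverse-electron-demand hetero-Diels–Alder (Prins-type) event. The closest known reactions are the Sc(OTf)3-catalysed three-component chroman synthesis from salicylaldehydes, trimethyl orthoformate and alkenes, and the chiral Brønsted acid-catalysed [4+2] cycloadditions of ortho-quinone methides with styrenes; an enol ester as 2π partner and the intermolecular asymmetric variant are the new elements. Ring C is closed by [4+2] annulation, C3–C4 bond formation leading and the six-membered O1–C2 closure following within the same transition state. The cis C2/C3 relationship should come from suprafacial addition to the (Z)-alkene, the absolute configuration (2R,3R) from the catalyst-shielded face of the oxocarbenium ion, and C4 (OMe cis, endo approach) is of no consequence because every later step ionises it. The step needs regioselectivity (C3 to C4, O1 to C2), secured by the donor strength of ring B against the acyloxy group, and retention of the alkene geometry, secured by O1 being pre-positioned over C2 so that closure should outrun C2–C3 rotation and acetoxy bridging.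

**Step 4**
Reactants: 9 (2R,3R,4R)-7,8-bis(benzyloxy)-2-[4-(benzyloxy)phenyl]-4-methoxychroman-3-yl acetate
Product: 11 (2R,3R,4R)-7,8-bis(benzyloxy)-2-[4-(benzyloxy)phenyl]chromane-3,4-diol (7,8,4'-tri-O-benzylteracacidin), via cis-hydroxy acetate 10 (not isolated)
Conditions: (+)-camphorsulfonic acid (10 mol%), acetone/H2O 9:1, 0 °C to rt; then K2CO3 (0.5 equiv), MeOH, rt
Reagents that add atoms: none
Why: Woodward-type cis hydroxylation: acid ionises the C4 methyl ether to the O1/O7-stabilised benzylic cation, the 3-O-acetyl group bridges it as a cis-fused 1,3-dioxolan-2-ylium ion on the α face, water adds to the dioxolanylium carbon and the ortho acid collapses to the cis hydroxy acetate (the C4 oxygen being the former acetyl carbonyl oxygen), so that C4–O should end cis to C3–O whatever the C4 configuration of 9; methanolysis then frees the diol.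

**Step 5**
Reactants: 11 7,8,4'-tri-O-benzylteracacidin; 12 1,1'-carbonyldiimidazole
Product: 13 7,8,4'-tri-O-benzylteracacidin 3,4-carbonate (cis-fused five-membered cyclic carbonate of 11, stereocentres arranged as in 11)
Conditions: CDI (1.5 equiv), DMAP (5 mol%), CH2Cl2, rt
Reagents that add atoms: 1,1'-carbonyldiimidazole (O=C(n1ccnc1)n1ccnc1)
Why: Carbonylation of a cis-1,2-diol with CDI touches no stereocentre, and the electron-poor, ring-constrained carbonate should keep C4–O of the lower unit from ionising in the two coupling steps.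

**Step 6**
Reactants: 9 monomer (electrophile, 1 equiv); 13 7,8,4'-tri-O-benzylteracacidin 3,4-carbonate (nucleophile, 3 equiv)
Product: 14 3-O-acetyl-7,8,4'-tri-O-benzylepioritin-(4β→6)-7,8,4'-tri-O-benzylteracacidin 3,4-carbonate
Conditions: TMSOTf (0.3 equiv), 4 Å MS, CH2Cl2, −78 to −40 °C, slow addition of 9; Et3N quench
Reagents that add atoms: none
Why: Friedel–Crafts interflavan coupling of the kind used for benzylated procyanidins: TMSOTf ionises C4–OMe of 9, the 3-O-acetyl group bridges the α face, and C6 of 13 (para to O1, ortho to O7) should attack C4 from the β face to set the 3,4-trans (4β) bond, excess 13 and slow addition of 9 holding back self-condensation.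

**Step 7**
Reactants: 9 monomer (electrophile, 1 equiv); 14 middle–lower dimer (nucleophile, 2 equiv)
Product: 15 3-O-acetyl-7,8,4'-tri-O-benzylepioritin-(4β→6)-3-O-acetyl-7,8,4'-tri-O-benzylepioritin-(4β→6)-7,8,4'-tri-O-benzylteracacidin 3,4-carbonate
Conditions: TMSOTf (0.3 equiv), 4 Å MS, CH2Cl2, −78 to −40 °C, slow addition of 9; Et3N quench
Reagents that add atoms: none
Why: Second Friedel–Crafts interflavan coupling under the same acetoxy-participation control, the only strongly activated free position of 14 being C6 of its acetylated unit (para to O1, ortho to O7), so that the upper 4β→6 bond should form trans to the upper 3-O-acetyl group.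

**Step 8**
Reactants: 15 protected trimer
Product: 16 7,8,4'-tri-O-benzylepioritin-(4β→6)-7,8,4'-tri-O-benzylepioritin-(4β→6)-7,8,4'-tri-O-benzylteracacidin (nona-O-benzyl ether of 17)
Conditions: NaOMe (0.5 equiv), MeOH/THF 1:1, rt
Reagents that add atoms: none
Why: Zemplén transesterification should remove both acetates and open the cyclic carbonate without touching a stereocentre or a benzyl ether.

**Step 9**
Reactants: 16 nona-O-benzyl ether
Product: 17 epioritin-(4β→6)-epioritin-(4β→6)-epioritin-4α-ol (CNP0140823.1)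
Conditions: H2 (1 atm), Pd(OH)2/C, THF/MeOH 1:1, rt; filtration and concentration under argon
Reagents that add atoms: none
Why: Hydrogenolysis of the nine aryl benzyl ethers in a neutral medium should leave the benzylic C4–OH of the lower unit, the O1–C2 bonds and the interflavan bonds intact.

**Compound list**

1 | 2,3,4-trihydroxybenzaldehyde | O=Cc1ccc(O)c(O)c1O | starting material
2 | benzyl bromide | BrCc1ccccc1 | starting material
3 | 3,4-bis(benzyloxy)-2-hydroxybenzaldehyde | O=Cc1ccc(OCc2ccccc2)c(OCc2ccccc2)c1O | intermediate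
4 | 1-(benzyloxy)-4-ethynylbenzene | C#Cc1ccc(OCc2ccccc2)cc1 | starting material
5 | acetic acid | CC(=O)O | starting material
6 | (Z)-2-[4-(benzyloxy)phenyl]ethenyl acetate | CC(=O)O/C=C\c1ccc(OCc2ccccc2)cc1 | intermediate
7 | trimethyl orthoformate | COC(OC)OC | starting material
8 | 2,3-bis(benzyloxy)-6-(dimethoxymethyl)phenol | COC(OC)c1ccc(OCc2ccccc2)c(OCc2ccccc2)c1O | intermediate
9 | (2R,3R,4R)-7,8-bis(benzyloxy)-2-[4-(benzyloxy)phenyl]-4-methoxychroman-3-yl acetate | c1cc2c(c(OCc3ccccc3)c1OCc1ccccc1)O[C@H](c1ccc(OCc3ccccc3)cc1)[C@H](OC(C)=O)[C@@H]2OC | intermediate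
10 | (2R,3R,4R)-7,8-bis(benzyloxy)-2-[4-(benzyloxy)phenyl]-4-hydroxychroman-3-yl acetate | c1cc2c(c(OCc3ccccc3)c1OCc1ccccc1)O[C@H](c1ccc(OCc3ccccc3)cc1)[C@H](OC(C)=O)[C@@H]2O | intermediate
11 | (2R,3R,4R)-7,8-bis(benzyloxy)-2-[4-(benzyloxy)phenyl]chromane-3,4-diol | c1cc2c(c(OCc3ccccc3)c1OCc1ccccc1)O[C@H](c1ccc(OCc3ccccc3)cc1)[C@H](O)[C@@H]2O | intermediate
12 | 1,1'-carbonyldiimidazole | O=C(n1ccnc1)n1ccnc1 | starting material
13 | 7,8,4'-tri-O-benzylteracacidin 3,4-carbonate | c1cc2c(c(OCc3ccccc3)c1OCc1ccccc1)O[C@H](c1ccc(OCc3ccccc3)cc1)[C@H](OC(=O)O5)[C@@H]25 | intermediate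
14 | 3-O-acetyl-7,8,4'-tri-O-benzylepioritin-(4β→6)-7,8,4'-tri-O-benzylteracacidin 3,4-carbonate | c1cc2c(c(OCc3ccccc3)c1OCc1ccccc1)O[C@H](c1ccc(OCc3ccccc3)cc1)[C@H](OC(C)=O)[C@H]2c1cc2c(c(OCc3ccccc3)c1OCc1ccccc1)O[C@H](c1ccc(OCc3ccccc3)cc1)[C@H](OC(=O)O5)[C@@H]25 | intermediate
15 | 3-O-acetyl-7,8,4'-tri-O-benzylepioritin-(4β→6)-3-O-acetyl-7,8,4'-tri-O-benzylepioritin-(4β→6)-7,8,4'-tri-O-benzylteracacidin 3,4-carbonate | c5ccccc5COc1ccc([C@H]2Oc3c(ccc(OCc5ccccc5)c3OCc5ccccc5)[C@H](c3cc4c(c(OCc5ccccc5)c3OCc5ccccc5)O[C@H](c3ccc(OCc5ccccc5)cc3)[C@H](OC(C)=O)[C@H]4c3cc4c(c(OCc5ccccc5)c3OCc5ccccc5)O[C@H](c3ccc(OCc5ccccc5)cc3)[C@H](OC(=O)O6)[C@@H]46)[C@H]2OC(C)=O)cc1 | intermediate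
16 | 7,8,4'-tri-O-benzylepioritin-(4β→6)-7,8,4'-tri-O-benzylepioritin-(4β→6)-7,8,4'-tri-O-benzylteracacidin | c5ccccc5COc1ccc([C@H]2Oc3c(ccc(OCc5ccccc5)c3OCc5ccccc5)[C@H](c3cc4c(c(OCc5ccccc5)c3OCc5ccccc5)O[C@H](c3ccc(OCc5ccccc5)cc3)[C@H](O)[C@H]4c3cc4c(c(OCc5ccccc5)c3OCc5ccccc5)O[C@H](c3ccc(OCc5ccccc5)cc3)[C@H](O)[C@@H]4O)[C@H]2O)cc1 | intermediate
17 | epioritin-(4β→6)-epioritin-(4β→6)-epioritin-4α-ol (CNP0140823.1) | Oc1ccc([C@H]2Oc3c(ccc(O)c3O)[C@H](c3cc4c(c(O)c3O)O[C@H](c3ccc(O)cc3)[C@H](O)[C@H]4c3cc4c(c(O)c3O)O[C@H](c3ccc(O)cc3)[C@H](O)[C@@H]4O)[C@H]2O)cc1 | target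

**Step count and risks**

Total step count: 9. Longest linear sequence: 8 steps (steps 1, 3, 4, 5, 6, 7, 8, 9); step 2 is a one-step branch.

Steps most likely to fail:

1. Step 3 (proposed new method). The risk is weak enantiofacial discrimination in the oxocarbenium/chiral-anion pair, possibly with partly stepwise closure that erodes the cis C2/C3 relationship. The fallback sets out from 3 (with 6 and 7) and gives up catalyst control: the known racemic three-component cycloaddition is run with Sc(OTf)3 (5 mol%) and HC(OMe)3 in CH2Cl2 at 0 °C, and the racemate is resolved by preparative chromatography on a chiral stationary phase. This separates 9 from its enantiomer (2S,3S,4S)-7,8-bis(benzyloxy)-2-[4-(benzyloxy)phenyl]-4-methoxychroman-3-yl acetate F1, and the route is rejoined at 9.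

2. Step 4. The risk is capture of the open C4 benzylic cation by water from the β face instead of addition to the dioxolanylium carbon, or re-ionisation of the product, either of which scrambles C4 of the lower unit. The fallback sets out from 9 and replaces water capture by an irreversible, ring-constrained carbonate closure. NaOMe in MeOH should give (2R,3R,4R)-7,8-bis(benzyloxy)-2-[4-(benzyloxy)phenyl]-4-methoxychroman-3-ol F2. Boc2O with DMAP should give its tert-butyl carbonate, tert-butyl (2R,3R,4R)-7,8-bis(benzyloxy)-2-[4-(benzyloxy)phenyl]-4-methoxychroman-3-yl carbonate F3. BF3·OEt2 (10 mol%) in CH2Cl2 at −40 °C then ionises C4, and the carbonate carbonyl oxygen closes on it from the face of O3 with loss of 2-methylpropene. This rejoins the route at 13 and bypasses 11 and step 5.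

3. Step 7. The risk is over-alkylation: the free C6 of the new upper unit and of unreacted 9 compete with 14 for the C4 cation, giving higher oligomers and consuming the dimer. The fallback sets out from 9 and caps the upper unit. NBS in CH2Cl2 at −20 °C should brominate C6 to give (2R,3R,4R)-7,8-bis(benzyloxy)-2-[4-(benzyloxy)phenyl]-6-bromo-4-methoxychroman-3-yl acetate F4. TMSOTf coupling of F4 with 14 (1.2 equiv) should give the capped trimer 6-bromo-3-O-acetyl-7,8,4'-tri-O-benzylepioritin-(4β→6)-3-O-acetyl-7,8,4'-tri-O-benzylepioritin-(4β→6)-7,8,4'-tri-O-benzylteracacidin 3,4-carbonate F5. NaOMe in MeOH/THF should give 6-bromo-7,8,4'-tri-O-benzylepioritin-(4β→6)-7,8,4'-tri-O-benzylepioritin-(4β→6)-7,8,4'-tri-O-benzylteracacidin F6. Hydrogenolysis with H2, Pd(OH)2/C and Et3N cleaves the C–Br bond together with the benzyl ethers, and the route is rejoined at 17.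

**Further compounds**

F1 | step 3 | (2S,3S,4S)-7,8-bis(benzyloxy)-2-[4-(benzyloxy)phenyl]-4-methoxychroman-3-yl acetate | c1cc2c(c(OCc3ccccc3)c1OCc1ccccc1)O[C@@H](c1ccc(OCc3ccccc3)cc1)[C@@H](OC(C)=O)[C@H]2OC
F2 | step 4 | (2R,3R,4R)-7,8-bis(benzyloxy)-2-[4-(benzyloxy)phenyl]-4-methoxychroman-3-ol | c1cc2c(c(OCc3ccccc3)c1OCc1ccccc1)O[C@H](c1ccc(OCc3ccccc3)cc1)[C@H](O)[C@@H]2OC
F3 | step 4 | tert-butyl (2R,3R,4R)-7,8-bis(benzyloxy)-2-[4-(benzyloxy)phenyl]-4-methoxychroman-3-yl carbonate | c1cc2c(c(OCc3ccccc3)c1OCc1ccccc1)O[C@H](c1ccc(OCc3ccccc3)cc1)[C@H](OC(=O)OC(C)(C)C)[C@@H]2OC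
F4 | step 7 | (2R,3R,4R)-7,8-bis(benzyloxy)-2-[4-(benzyloxy)phenyl]-6-bromo-4-methoxychroman-3-yl acetate | Brc1cc2c(c(OCc3ccccc3)c1OCc1ccccc1)O[C@H](c1ccc(OCc3ccccc3)cc1)[C@H](OC(C)=O)[C@@H]2OC
F5 | step 7 | 6-bromo-3-O-acetyl-7,8,4'-tri-O-benzylepioritin-(4β→6)-3-O-acetyl-7,8,4'-tri-O-benzylepioritin-(4β→6)-7,8,4'-tri-O-benzylteracacidin 3,4-carbonate | c5ccccc5COc1ccc([C@H]2Oc3c(cc(Br)c(OCc5ccccc5)c3OCc5ccccc5)[C@H](c3cc4c(c(OCc5ccccc5)c3OCc5ccccc5)O[C@H](c3ccc(OCc5ccccc5)cc3)[C@H](OC(C)=O)[C@H]4c3cc4c(c(OCc5ccccc5)c3OCc5ccccc5)O[C@H](c3ccc(OCc5ccccc5)cc3)[C@H](OC(=O)O6)[C@@H]46)[C@H]2OC(C)=O)cc1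
F6 | step 7 | 6-bromo-7,8,4'-tri-O-benzylepioritin-(4β→6)-7,8,4'-tri-O-benzylepioritin-(4β→6)-7,8,4'-tri-O-benzylteracacidin | c5ccccc5COc1ccc([C@H]2Oc3c(cc(Br)c(OCc5ccccc5)c3OCc5ccccc5)[C@H](c3cc4c(c(OCc5ccccc5)c3OCc5ccccc5)O[C@H](c3ccc(OCc5ccccc5)cc3)[C@H](O)[C@H]4c3cc4c(c(OCc5ccccc5)c3OCc5ccccc5)O[C@H](c3ccc(OCc5ccccc5)cc3)[C@H](O)[C@@H]4O)[C@H]2O)cc1
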